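**Retrosynthetic overview** (daucane numbering: C1 = quaternary C–Me, C4 = carbinol with iPr, C5 = ring-fusion CH, C6 = ester carbinol, C8=C9 = alkene)

1. Ferutinin ⇒ C6–O acylation and desilylation of 4‑O‑TBS‑jaeschkeanadiol (8).
2. Ring B (cycloheptene) is formed last: the C6–C7 bond comes from a cathodic Sm(II)-mediated 7‑endo ketyl–olefin cyclisation with β‑silyloxy elimination, which also places C8=C9 and sets C6.
3. C1 (quaternary methyl) comes from cuprate addition to a cyclopentene carbaldehyde; C5 is then set by equilibration of the α‑formyl centre.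
4. Ring A (cyclopentene) is formed first, by enamine aldol condensation of a keto‑aldehyde; the C7–C9 side chain comes from a kinetic aldol with methacrolein.
5. The keto‑acetal comes from ozonolysis of (S)‑terpinen‑4‑ol, whose carbinol carbon becomes C4 and controls C1, C5 and C6.

Assumption: (S)‑(+)‑terpinen‑4‑ol (high ee), methacrolein and 4‑[(tert‑butyldimethylsilyl)oxy]benzoic acid are purchased.

---

**Step 1**
Reactants: 1, (S)‑terpinen‑4‑ol
Product: 2, (S)‑terpinen‑4‑yl TBS ether
Conditions: TBSOTf, 2,6‑lutidine, CH2Cl2, 0 °C → rt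
Reagents that add atoms: TBSOTf, CC(C)(C)[Si](C)(C)OS(=O)(=O)C(F)(F)F
Why: Silyl‑triflate silylation of the hindered tertiary alcohol; it blocks hemiketal formation, retro‑aldol and dehydration in the later β‑oxy carbonyl intermediates, and the purchased stereocentre (future C4) is untouched.

**Step 2**
Reactants: 2
Product: 3, (5S)‑5‑(TBS‑oxy)‑7,7‑dimethoxy‑5‑isopropylheptan‑2‑one
Conditions: O3, CH2Cl2–MeOH, −78 °C; TsOH (cat.), → rt; NaHCO3; Me2S
Reagents that add atoms: ozone, [O-][O+]=O; methanol, CO
Why: Ozonolysis with in situ end differentiation: the carbonyl oxide at the more substituted carbon is trapped by MeOH, the free aldehyde is acetalised, and Me2S then releases the methyl ketone, giving ketone and masked aldehyde in one pot.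

**Step 3**
Reactants: 3; 4, methacrolein
Product: 5, (8S,3RS)‑3,8‑bis(TBS‑oxy)‑10,10‑dimethoxy‑2‑methyl‑8‑isopropyldec‑1‑en‑5‑one
Conditions: LDA, THF, −78 °C; 4; then TBSOTf, −78 °C
Reagents that add atoms: methacrolein, CC(=C)C=O; TBSOTf, CC(C)(C)[Si](C)(C)OS(=O)(=O)C(F)(F)F
Why: The kinetic (methyl-side) lithium enolate undergoes 1,2‑aldol addition to the enal and the aldolate is capped in situ; this installs C7–C9 and C14 with the future leaving group on C9, whose configuration is irrelevant because it is destroyed in step 6.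

**Step 4**
Reactants: 5
Product: 6, (5R)‑2‑[2‑(TBS‑oxy)‑3‑methylbut‑3‑enyl]‑5‑(TBS‑oxy)‑5‑isopropylcyclopent‑1‑ene‑1‑carbaldehyde
Conditions: PPTS, acetone–H2O, 50 °C; then piperidine, AcOH, PhMe, rt
Reagents that add atoms: none
Why: Acetal hydrolysis followed by amine‑catalysed intramolecular aldol condensation: the aldehyde enamine attacks the ketone (5‑membered ring A) and the only free hydroxyl, the new tertiary aldol OH, is eliminated to give the conjugated enal.

**Step 5**
Reactants: 6
Product: 7, (1R,2R,5R)‑2‑[2‑(TBS‑oxy)‑3‑methylbut‑3‑enyl]‑5‑(TBS‑oxy)‑2‑methyl‑5‑isopropylcyclopentane‑1‑carbaldehyde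
Conditions: Me2CuLi, TMSCl, THF, −78 → −30 °C; H3O+; then DBU (cat.), CH2Cl2, 0 °C
Reagents that add atoms: lithium dimethylcuprate, [Li+].C[Cu-]C
Why: TMSCl‑accelerated Gilman 1,4‑addition creates the C1 quaternary centre, with methyl entering anti to the isopropyl group (held pseudo‑axial by A1,2 strain with the formyl group; the O‑silyl group has a small 1,3‑demand), so Me ends cis to the C4 oxygen; base epimerisation of the α‑formyl centre then places CHO trans to both the isopropyl and the side chain, setting C5.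

**Step 6**
Reactants: 7
Product: 8, (3R,3aS,4S,8aR)‑3‑(TBS‑oxy)‑3‑isopropyl‑6,8a‑dimethyl‑1,2,3,3a,4,5,8,8a‑octahydroazulen‑4‑ol (4‑O‑TBS‑jaeschkeanadiol)
Conditions: SmI2 (20 mol %), HMPA, TMSCl, n‑Bu4NPF6, THF, divided cell, C cathode, −1.6 V vs SCE, 5 mM, rt; then K2CO3, MeOH
Reagents that add atoms: none
Why: Proposed new method: Sm(II) regenerated at the cathode forms the Sm(III) ketyl of the aldehyde, which adds 7‑endo to the CH2 terminus of the 1,1‑disubstituted alkene; the tertiary radical is reduced by a second Sm(II) and the organosamarium β‑eliminates the C9 silanolate, fixing the alkene at C8=C9, while TMSCl turns over the Sm–O bonds and the low steady‑state Sm(II) and high dilution suppress pinacol coupling. The trans‑1,2 tethers enforce the trans ring fusion and the bulky O–Sm sits equatorial in the chair‑like transition state, giving the 6α‑alcohol (H5/H6 trans‑diaxial). The closest known chemistry is stoichiometric SmI2 ketyl–olefin coupling/β‑elimination and 8‑endo ketyl–olefin cyclisation, plus electrochemical regeneration of Sm(II).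

**Step 7**
Reactants: 8; 9, 4‑[(tert‑butyldimethylsilyl)oxy]benzoic acid
Product: 10, bis‑TBS ferutinin
Conditions: EDC·HCl, DMAP, CH2Cl2, rt
Reagents that add atoms: 4‑(TBS‑oxy)benzoic acid, OC(=O)c1ccc(O[Si](C)(C)C(C)(C)C)cc1
Why: Steglich esterification of the only free hydroxyl (secondary, equatorial), with retention at C6.

**Step 8**
Reactants: 10
Product: 11, ferutinin
Conditions: HF·pyridine, THF–pyridine, 0 °C → rt
Reagents that add atoms: none
Why: Fluoride desilylation removes the aryl and the tertiary alkyl TBS ethers under non‑basic conditions, so the benzoate neither migrates nor hydrolyses.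

---

**Compound list**

1 | (S)‑terpinen‑4‑ol | CC1=CC[C@](O)(C(C)C)CC1 | starting material
2 | (S)‑terpinen‑4‑yl TBS ether | CC1=CC[C@](O[Si](C)(C)C(C)(C)C)(C(C)C)CC1 | intermediate
3 | (5S)‑5‑(TBS‑oxy)‑7,7‑dimethoxy‑5‑isopropylheptan‑2‑one | CC(=O)CC[C@@](O[Si](C)(C)C(C)(C)C)(C(C)C)CC(OC)OC | intermediate
4 | methacrolein | CC(=C)C=O | starting material
5 | (8S)‑3,8‑bis(TBS‑oxy)‑10,10‑dimethoxy‑2‑methyl‑8‑isopropyldec‑1‑en‑5‑one (C3 epimers) | C=C(C)C(O[Si](C)(C)C(C)(C)C)CC(=O)CC[C@@](O[Si](C)(C)C(C)(C)C)(C(C)C)CC(OC)OC | intermediate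
6 | (5R)‑2‑[2‑(TBS‑oxy)‑3‑methylbut‑3‑enyl]‑5‑(TBS‑oxy)‑5‑isopropylcyclopent‑1‑ene‑1‑carbaldehyde | C=C(C)C(O[Si](C)(C)C(C)(C)C)CC1=C(C=O)[C@](O[Si](C)(C)C(C)(C)C)(C(C)C)CC1 | intermediate
7 | (1R,2R,5R)‑2‑[2‑(TBS‑oxy)‑3‑methylbut‑3‑enyl]‑5‑(TBS‑oxy)‑2‑methyl‑5‑isopropylcyclopentane‑1‑carbaldehyde | C=C(C)C(O[Si](C)(C)C(C)(C)C)C[C@@]1(C)CC[C@@](O[Si](C)(C)C(C)(C)C)(C(C)C)[C@@H]1C=O | intermediate
8 | 4‑O‑TBS‑jaeschkeanadiol | CC1=CC[C@@]2(C)CC[C@@](O[Si](C)(C)C(C)(C)C)(C(C)C)[C@@H]2[C@@H](O)C1 | intermediate
9 | 4‑[(tert‑butyldimethylsilyl)oxy]benzoic acid | OC(=O)c1ccc(O[Si](C)(C)C(C)(C)C)cc1 | starting material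
10 | bis‑TBS ferutinin | CC1=CC[C@@]2(C)CC[C@@](O[Si](C)(C)C(C)(C)C)(C(C)C)[C@@H]2[C@@H](OC(=O)c2ccc(O[Si](C)(C)C(C)(C)C)cc2)C1 | intermediate
11 | ferutinin | CC1=CC[C@@]2(C)CC[C@@](O)(C(C)C)[C@@H]2[C@@H](OC(=O)c2ccc(O)cc2)C1 | target

---

**Total steps:** 8. **Longest linear sequence:** 8 (from 1).

**Steps most likely to fail, with fallbacks**

1. **Step 6 (the proposed new cathodic Sm‑ketyl 7‑endo cyclisation/β‑elimination).** Risks are simple aldehyde reduction, pinacol coupling, or the wrong C6 epimer. Fallback with known chemistry only: add vinylmagnesium bromide to 7, close the seven‑membered ring by ring‑closing metathesis (Grubbs II) onto the isopropenyl group (giving C7=C8), then, after acylating C6–OH, free the secondary C9 alcohol and apply a Myers reductive allylic transposition (NBSH, PPh3, DEAD) to move the alkene to C8=C9. If C6 is wrong, oxidise and reduce under thermodynamic (dissolving‑metal) conditions to the equatorial alcohol.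

2. **Step 5 (conjugate methylation of a hindered tetrasubstituted enal, and its facial selectivity).** Fallback: reduce 6 to the allylic alcohol (DIBAL), carry out a hydroxyl‑directed Simmons–Smith cyclopropanation (Et2Zn, CH2I2), re‑oxidise to the aldehyde, and open the cyclopropyl aldehyde reductively (Li/NH3) to reveal the angular methyl; then equilibrate C5 as before.

3. **Step 3 (kinetic cross‑aldol with methacrolein and in situ silylation).** Fallback: install the side chain on the intact cyclohexene before ring cleavage. Epoxidise 1 (VO(acac)2, TBHP), isomerise with Et2NLi to the exocyclic allylic alcohol, O‑methallylate, and run a [2,3]‑Wittig rearrangement to give the same C9 carbinol/isopropenyl unit; then bis‑silylate, ozonolyse the ring alkene selectively, and rejoin the route at step 4.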